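**Plan**
- Retrosynthesis: the side-chain ester C–O bond is cut first (free (R)-carbinol plus 3-methylbut-2-enoic acid). Ring A of the 5,8-dihydroxy-1,4-naphthoquinone is then cut at C2=C3 and at C4–C4a, giving a 2-acyl-1,4-benzoquinone and a two-carbon enediol bis(silyl) ether (C3–C4). Last come C1–C2 (acyl-anion alkylation with an epoxide) and the CH2–vinyl bond of the side chain.
- Enabling feature: ring B is a hydroquinone that can be carried as its quinone. In that form the fusion carbon C4a is β to two carbonyls (C8=O and the C1 acyl C=O) and is electrophilic, and C2 is the nucleophilic α-CH2 of the C1 ketone. The [4+2] product is the 1,4,5,8-tetrol (leuco) form, which air oxidises to the naphthazarin, so the phenols need no protection.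
- Forward: ring B is bought as 2,5-dimethoxybenzaldehyde, and its formyl carbon (C1) is joined as a lithiated dithiane to the chiral epoxide. Dithiane hydrolysis and oxidative demethylation give the acylquinone, ring A is closed in one flask, and desilylation and esterification finish the route.
- Stereochemistry: the only stereocentre (C1', R) comes from (R)-epichlorohydrin; no later step makes or breaks a bond at this carbon.

Key step: step 8

Remark: the target is taken as the 3-methylbut-2-enoate of (R)-shikonin. Atom numbers are those of the naphthalene-1,4-dione core: C2 carries the side chain, C3 is the ring CH, C4a and C8a are the fusion carbons, ring A is the substituted ring, ring B the other, and C1' is the carbinol carbon.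

Step 1
Reactants: 1 2,5-dimethoxybenzaldehyde
Product: 2 2-(2,5-dimethoxyphenyl)-1,3-dithiane
Conditions: HS(CH2)3SH, BF3·OEt2 (cat.), CH2Cl2, 0 °C → rt
Reagents that add atoms: propane-1,3-dithiol SCCCS
Why: BF3-catalysed thioacetalisation of an electron-rich benzaldehyde is reliable and turns the formyl carbon (later C1) into an acyl-anion equivalent (dithiane umpolung).

Step 2
Reactants: 3 (R)-epichlorohydrin; 4 2-methylprop-1-en-1-ylmagnesium bromide
Product: 6 (2R)-2-(3-methylbut-2-en-1-yl)oxirane, via chlorohydrin (2R)-1-chloro-5-methylhex-4-en-2-ol 5 (not isolated)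
Conditions: CuI (10 mol %), THF, −40 → −20 °C; then NaOH (aq), 0 °C → rt
Reagents that add atoms: none
Why: CuI-catalysed SN2 opening of the epoxide by the vinyl Grignard reagent at the unsubstituted ring carbon, then base-induced intramolecular Williamson closure of chlorohydrin 5 at the CH2Cl carbon, never breaks a bond at the stereocentre, so the (R) configuration of the chiral-pool epichlorohydrin should be carried into 6.

Step 3
Reactants: 2 2-(2,5-dimethoxyphenyl)-1,3-dithiane; 6 (2R)-2-(3-methylbut-2-en-1-yl)oxirane
Product: 8 (2R)-1-[2-(2,5-dimethoxyphenyl)-1,3-dithian-2-yl]-5-methylhex-4-en-2-ol, via lithiated dithiane 2-lithio-2-(2,5-dimethoxyphenyl)-1,3-dithiane 7 (not isolated)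
Conditions: n-BuLi, THF, −30 °C; then 6, −30 → 0 °C; then H2O
Reagents that add atoms: none
Why: Corey–Seebach alkylation, in which lithiated dithiane 7 opens the terminal epoxide at its CH2 carbon by SN2, should form the C1–C2 bond and leave the (R) carbinol centre untouched.

Step 4
Reactants: 8 (2R)-1-[2-(2,5-dimethoxyphenyl)-1,3-dithian-2-yl]-5-methylhex-4-en-2-ol
Product: 9 tert-butyl{[(2R)-1-[2-(2,5-dimethoxyphenyl)-1,3-dithian-2-yl]-5-methylhex-4-en-2-yl]oxy}dimethylsilane
Conditions: TBSOTf, 2,6-lutidine, CH2Cl2, −78 → 0 °C
Reagents that add atoms: tert-butyldimethylsilyl trifluoromethanesulfonate CC(C)(C)[Si](C)(C)OS(=O)(=O)C(F)(F)F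
Why: Silylation of the secondary alcohol with a silyl triflate is routine, and the silyl ether later blocks retro-aldol cleavage, β-elimination and oxa-Michael addition of this oxygen.

Step 5
Reactants: 9 tert-butyl{[(2R)-1-[2-(2,5-dimethoxyphenyl)-1,3-dithian-2-yl]-5-methylhex-4-en-2-yl]oxy}dimethylsilane
Product: 10 (3R)-3-[(tert-butyldimethylsilyl)oxy]-1-(2,5-dimethoxyphenyl)-6-methylhept-5-en-1-one
Conditions: MeI, CaCO3, MeCN/H2O, 45 °C
Reagents that add atoms: water O
Why: S-Alkylative hydrolysis of the 1,3-dithiane under buffered conditions should release the aryl ketone without touching the silyl ether, the trisubstituted alkene or the stereocentre β to the carbonyl.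

Step 6
Reactants: 10 (3R)-3-[(tert-butyldimethylsilyl)oxy]-1-(2,5-dimethoxyphenyl)-6-methylhept-5-en-1-one
Product: 11 2-{(3R)-3-[(tert-butyldimethylsilyl)oxy]-6-methylhept-5-enoyl}cyclohexa-2,5-diene-1,4-dione
Conditions: (NH4)2Ce(NO3)6, MeCN/H2O, 0 °C, used at once
Reagents that add atoms: water O
Why: Oxidative demethylation of a 1,4-dimethoxybenzene by tetravalent cerium (two one-electron oxidations and attack of water) is an established route to 2-acyl-1,4-benzoquinones, and the cold, short exposure should spare the silyl ether and the alkene.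

Step 7
Reactants: 12 [(tert-butyldimethylsilyl)oxy]acetaldehyde
Product: 13 (Z)-1,2-bis[(tert-butyldimethylsilyl)oxy]ethene
Conditions: TBSOTf, Et3N, CH2Cl2, 0 °C → rt
Reagents that add atoms: tert-butyldimethylsilyl trifluoromethanesulfonate CC(C)(C)[Si](C)(C)OS(=O)(=O)C(F)(F)F
Why: Enol silylation of the aldehyde with a silyl triflate and a tertiary amine should give the enediol bis(silyl) ether, whose geometry is of no consequence because both of its carbons become sp2 ring carbons.

Step 8
Reactants: 11 2-{(3R)-3-[(tert-butyldimethylsilyl)oxy]-6-methylhept-5-enoyl}cyclohexa-2,5-diene-1,4-dione; 13 (Z)-1,2-bis[(tert-butyldimethylsilyl)oxy]ethene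
Product: 16 5,8-dihydroxy-2-{(1R)-1-[(tert-butyldimethylsilyl)oxy]-4-methylpent-3-en-1-yl}naphthalene-1,4-dione, via cyclic silyl acetal Michael adduct 14 (not isolated), via leuco naphthalene-1,4,5,8-tetrol 15 (not isolated)
Conditions: MeCN, −20 → 0 °C; then K2CO3, MeOH, 0 °C → rt, argon; then air, aq. NH4Cl
Reagents that add atoms: none
Why: Proposed new method: one of the two equivalent carbons of 13 adds to C4a of the acylquinone (Mukaiyama–Michael addition, forming C4–C4a), ring B re-aromatises to the hydroquinone and the C3 oxocarbenium ion is held as cyclic silyl acetal 14; methanolic K2CO3 then unmasks the C3 aldehyde, the enolate of the C1 aryl ketone attacks it from C2, water is lost to give C2=C3, loss of the C4 proton aromatises ring A to tetrol 15, and air oxidises 15 to the naphthazarin. The closest known reaction types are the uncatalysed conjugate addition and [3+2] annulation of silyl enol ethers with 2-acyl-1,4-benzoquinones and the Robinson-type intramolecular aldol condensation, and what is new is their union into a [4+2] benzannulation of an acylquinone. Ring A closes by a 6-(enolendo)-exo-trig aldol addition, while the transient five-membered silyl acetal ring forms by 5-exo-trig attack of O5 on the oxocarbenium ion and is opened again. No new stereocentre survives, because the transient centres at C3 and C4 are erased on aromatisation and the C1' centre, held as its silyl ether, takes no part. The step needs site selectivity for C4a over C6 and C7, which should be secured because C4a is the only ring carbon β to two carbonyl groups, and it needs the aldol closure to outrun α-ketol isomerisation of the aldehyde and β-elimination at C1', which should be secured by keeping O4 and O1' silylated until ring A is aromatic; the orientation of the two-carbon unit is not an issue because 13 is symmetric.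

Step 9
Reactants: 16 5,8-dihydroxy-2-{(1R)-1-[(tert-butyldimethylsilyl)oxy]-4-methylpent-3-en-1-yl}naphthalene-1,4-dione
Product: 17 5,8-dihydroxy-2-[(1R)-1-hydroxy-4-methylpent-3-en-1-yl]naphthalene-1,4-dione
Conditions: HF·pyridine, THF, 0 °C → rt
Reagents that add atoms: none
Why: Fluoride-mediated cleavage of the secondary silyl ether under weakly acidic conditions avoids the base-sensitive naphthazarin anion and should leave the carbinol centre and the prenyl-type alkene intact.

Step 10
Reactants: 17 5,8-dihydroxy-2-[(1R)-1-hydroxy-4-methylpent-3-en-1-yl]naphthalene-1,4-dione; 18 3-methylbut-2-enoic acid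
Product: 19 (1R)-1-(5,8-dihydroxy-1,4-dioxo-1,4-dihydronaphthalen-2-yl)-4-methylpent-3-en-1-yl 3-methylbut-2-enoate
Conditions: DCC, DMAP (cat.), CH2Cl2, 0 °C → rt
Reagents that add atoms: none
Why: Steglich esterification should acylate only the side-chain alcohol, because the two peri phenols are locked in strong hydrogen bonds to the quinone carbonyls and are poor nucleophiles, and the carbinol C–O bond is not broken (retention).

**Compound list**
1 | 2,5-dimethoxybenzaldehyde | COc1ccc(OC)c(C=O)c1 | starting material
2 | 2-(2,5-dimethoxyphenyl)-1,3-dithiane | COc1ccc(OC)c(c1)C1SCCCS1 | intermediate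
3 | (R)-epichlorohydrin | ClC[C@H]1CO1 | starting material
4 | 2-methylprop-1-en-1-ylmagnesium bromide | CC(C)=C[Mg]Br | starting material
5 | (2R)-1-chloro-5-methylhex-4-en-2-ol | CC(C)=CC[C@@H](O)CCl | intermediate
6 | (2R)-2-(3-methylbut-2-en-1-yl)oxirane | CC(C)=CC[C@@H]1CO1 | intermediate
7 | 2-lithio-2-(2,5-dimethoxyphenyl)-1,3-dithiane | [Li]C1(SCCCS1)c1cc(OC)ccc1OC | intermediate
8 | (2R)-1-[2-(2,5-dimethoxyphenyl)-1,3-dithian-2-yl]-5-methylhex-4-en-2-ol | CC(C)=CC[C@@H](O)CC1(SCCCS1)c1cc(OC)ccc1OC | intermediate
9 | tert-butyl{[(2R)-1-[2-(2,5-dimethoxyphenyl)-1,3-dithian-2-yl]-5-methylhex-4-en-2-yl]oxy}dimethylsilane | CC(C)=CC[C@@H](O[Si](C)(C)C(C)(C)C)CC1(SCCCS1)c1cc(OC)ccc1OC | intermediate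
10 | (3R)-3-[(tert-butyldimethylsilyl)oxy]-1-(2,5-dimethoxyphenyl)-6-methylhept-5-en-1-one | CC(C)=CC[C@@H](O[Si](C)(C)C(C)(C)C)CC(=O)c1cc(OC)ccc1OC | intermediate
11 | 2-{(3R)-3-[(tert-butyldimethylsilyl)oxy]-6-methylhept-5-enoyl}cyclohexa-2,5-diene-1,4-dione | CC(C)=CC[C@@H](O[Si](C)(C)C(C)(C)C)CC(=O)C1=CC(=O)C=CC1=O | intermediate
12 | [(tert-butyldimethylsilyl)oxy]acetaldehyde | CC(C)(C)[Si](C)(C)OCC=O | starting material
13 | (Z)-1,2-bis[(tert-butyldimethylsilyl)oxy]ethene | CC(C)(C)[Si](C)(C)O/C=C\O[Si](C)(C)C(C)(C)C | intermediate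
14 | (3R)-1-{2,3-bis[(tert-butyldimethylsilyl)oxy]-5-hydroxy-2,3-dihydro-1-benzofuran-4-yl}-3-[(tert-butyldimethylsilyl)oxy]-6-methylhept-5-en-1-one (mixture at the two acetal-ring centres) | CC(C)=CC[C@@H](O[Si](C)(C)C(C)(C)C)CC(=O)c1c(O)ccc2OC(O[Si](C)(C)C(C)(C)C)C(O[Si](C)(C)C(C)(C)C)c12 | intermediate
15 | 2-{(1R)-1-[(tert-butyldimethylsilyl)oxy]-4-methylpent-3-en-1-yl}naphthalene-1,4,5,8-tetrol | CC(C)=CC[C@@H](O[Si](C)(C)C(C)(C)C)c1cc(O)c2c(O)ccc(O)c2c1O | intermediate
16 | 5,8-dihydroxy-2-{(1R)-1-[(tert-butyldimethylsilyl)oxy]-4-methylpent-3-en-1-yl}naphthalene-1,4-dione | CC(C)=CC[C@@H](O[Si](C)(C)C(C)(C)C)C1=CC(=O)c2c(O)ccc(O)c2C1=O | intermediate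
17 | 5,8-dihydroxy-2-[(1R)-1-hydroxy-4-methylpent-3-en-1-yl]naphthalene-1,4-dione ((R)-shikonin) | CC(C)=CC[C@@H](O)C1=CC(=O)c2c(O)ccc(O)c2C1=O | intermediate
18 | 3-methylbut-2-enoic acid | CC(C)=CC(=O)O | starting material
19 | (1R)-1-(5,8-dihydroxy-1,4-dioxo-1,4-dihydronaphthalen-2-yl)-4-methylpent-3-en-1-yl 3-methylbut-2-enoate | CC(C)=CC[C@@H](OC(=O)C=C(C)C)C1=CC(=O)c2c(O)ccc(O)c2C1=O | target

Total step count: 10. Longest linear sequence: 8 steps (steps 2, 3, 4, 5, 6, 8, 9, 10).

**Steps most likely to fail**

Step 8 (Proposed new method). Several processes could divert it: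
- the conjugate addition may be sluggish or go to C6/C7;
- the silyl acetal may fail to open in methanolic base;
- the adduct may eliminate to a benzofuran;
- a 1,2-silyl shift followed by α-ketol isomerisation of the aldehyde may occur;
- silanol may be lost by β-elimination at C1' before ring A closes.

The fallback uses known reaction types in two isolated stages, with the two-carbon unit brought in as the free aldehyde. It sets out from quinone 11 and aldehyde 12. Enamine-catalysed α-arylation of the aldehyde by the quinone (2-[diphenyl(trimethylsilyloxy)methyl]pyrrolidine, 10 mol %, EtOH/H2O, 0 °C) should give, after rearomatisation of ring B and hemiacetal closure, the lactol (3R)-3-[(tert-butyldimethylsilyl)oxy]-1-{3-[(tert-butyldimethylsilyl)oxy]-2,5-dihydroxy-2,3-dihydro-1-benzofuran-4-yl}-6-methylhept-5-en-1-one F1. Separate treatment with piperidinium acetate in toluene under argon (Knoevenagel-type intramolecular aldol condensation and aromatisation), then K2CO3/MeOH and air, should pass through tetrol 15 and come back to the route at 16.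

Step 6. The acyl-deactivated ring may be oxidised incompletely. The acidic aqueous oxidant may also strip the silyl ether, after which the freed hydroxyl would add to the quinone. Oxidative attack on the trisubstituted alkene is a third possibility. The fallback sets out from ketone 10 and unmasks the quinone in two milder stages. BCl3 in CH2Cl2 at −78 °C should cleave only the methyl ether ortho to the ketone (chelation-assisted dealkylation) to give (3R)-3-[(tert-butyldimethylsilyl)oxy]-1-(2-hydroxy-5-methoxyphenyl)-6-methylhept-5-en-1-one F2. Oxidation of this p-methoxyphenol with PhI(OAc)2 in MeCN/H2O at 0 °C (near-neutral oxidative dealkylation) should come back to the route at 11.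

Step 10. Conversion may be low, with N-acylurea formation, competing acylation of a phenol, or deconjugation of the dimethylacryloyl group. The fallback sets out from 17 and replaces selective acylation by exhaustive acylation and selective deacylation. 3-Methylbut-2-enoic anhydride with DMAP in CH2Cl2 should give the tris-ester (1R)-1-[5,8-bis(3-methylbut-2-enoyloxy)-1,4-dioxo-1,4-dihydronaphthalen-2-yl]-4-methylpent-3-en-1-yl 3-methylbut-2-enoate F3. NH3 in MeOH at −20 °C should then cleave only the two labile aryl esters peri to the quinone carbonyls and come back to the route at 19.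

Further compounds
F1 | step 8 | (3R)-3-[(tert-butyldimethylsilyl)oxy]-1-{3-[(tert-butyldimethylsilyl)oxy]-2,5-dihydroxy-2,3-dihydro-1-benzofuran-4-yl}-6-methylhept-5-en-1-one | CC(C)=CC[C@@H](O[Si](C)(C)C(C)(C)C)CC(=O)c1c(O)ccc2OC(O)C(O[Si](C)(C)C(C)(C)C)c12
F2 | step 6 | (3R)-3-[(tert-butyldimethylsilyl)oxy]-1-(2-hydroxy-5-methoxyphenyl)-6-methylhept-5-en-1-one | CC(C)=CC[C@@H](O[Si](C)(C)C(C)(C)C)CC(=O)c1cc(OC)ccc1O
F3 | step 10 | (1R)-1-[5,8-bis(3-methylbut-2-enoyloxy)-1,4-dioxo-1,4-dihydronaphthalen-2-yl]-4-methylpent-3-en-1-yl 3-methylbut-2-enoate | CC(C)=CC[C@@H](OC(=O)C=C(C)C)C1=CC(=O)c2c(OC(=O)C=C(C)C)ccc(OC(=O)C=C(C)C)c2C1=O
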